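## Retrosynthetic overview

1. Numbering used: ring B = C1 (bears the side chain), C2, C3, C4 (bears CH3); ring A (arene) = C4a, C5 (OH), C6 (OH), C7 (CO2H), C8, C8a; side chain = C11 (bears C20H2OH), C12–C14, C15 (bears CH3), C16H2OH. The last operations are C7 carboxylation by MOM-directed ortho-lithiation of the finished tetralin and one acid deprotection.
2. Key disconnection: C2–C3 of ring B (made as C2=C3) together with C13–C14 of the side chain, both by olefin metathesis in one operation. The enabling feature is that C1 and C4 are benzylic methines on the adjacent arene carbons C8a and C4a and are joined only through the C2–C3 ethano unit, so ring B is the retron of a ring-closing metathesis of two ortho benzylic alkenyl arms; the unbranched C12–C14 chain is the retron of a cross-metathesis.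
3. C1 and C11 are set together by iridium/enamine dual-catalytic α-allylation of pent-4-enal with an aryl vinyl carbinol; C15 is bought (Roche ester).
4. C4 is set by Pd-catalysed asymmetric O-allylation of the C5 phenol and relayed to carbon by an aromatic Claisen rearrangement into C4a (C5–O is ortho to C4a).
5. Ring order: ring A is bought (3,4-dihydroxybenzaldehyde); a transient cyclopentene (C1, C2, C13, C12, C11) forms and is cleaved again inside the key step; ring B closes last.

Key step: step 12

## Remarks on the chemistry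

- Assumption for step 3: the (S,S)-ligand is taken to give the (S)-ether 5; if the sense is the opposite, the (R,R)-ligand is used.
- Assumption for step 7: the (R)-ligand/(R)-amine pairing is taken to give the (2S,3S) product; the method is stereodivergent, so one of the four pairings gives it.

## Route

Step 1
Reactants: 1 3,4-dihydroxybenzaldehyde
Product: 2 3-hydroxy-4-(methoxymethoxy)benzaldehyde
Conditions: MOMCl (1.05 equiv), K2CO3 (1.1 equiv), acetone, 0 °C to rt
Reagents that add atoms: chloromethyl methyl ether, COCCl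
Why: Williamson-type O-alkylation in which the 4-OH, para to the formyl group and therefore the more acidic phenol, is alkylated selectively by one equivalent of a weak base.

Step 2
Reactants: 3 rac-(3E)-pent-3-en-2-ol
Product: 4 rac-methyl (3E)-pent-3-en-2-yl carbonate
Conditions: ClCO2Me, pyridine, CH2Cl2, 0 °C
Reagents that add atoms: methyl chloroformate, COC(=O)Cl
Why: Standard acylation of a secondary allylic alcohol gives the carbonate that serves as the ionisable leaving group for π-allyl chemistry.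

Step 3
Reactants: 2 3-hydroxy-4-(methoxymethoxy)benzaldehyde; 4 rac-methyl (3E)-pent-3-en-2-yl carbonate
Product: 5 4-(methoxymethoxy)-3-{[(2S,3E)-pent-3-en-2-yl]oxy}benzaldehyde
Conditions: Pd2(dba)3·CHCl3 (1 mol %), (S,S)-DACH-phenyl Trost ligand (3 mol %), CH2Cl2, rt
Reagents that add atoms: none
Why: Tsuji–Trost asymmetric allylic etherification, in which zerovalent palladium ionises both enantiomers of 4 to the same symmetrical 1,3-dimethylallyl complex and the chiral ligand directs the phenol to one of the two enantiotopic termini, setting the O-bearing stereocenter that is later relayed to C4.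

Step 4
Reactants: 5 4-(methoxymethoxy)-3-{[(2S,3E)-pent-3-en-2-yl]oxy}benzaldehyde
Product: 7 3-hydroxy-4-(methoxymethoxy)-2-[(2R,3E)-pent-3-en-2-yl]benzaldehyde, via ortho-dienone 6 (not isolated)
Conditions: Eu(fod)3 (10 mol %), CHCl3, 50 °C
Reagents that add atoms: none
Why: Aromatic Claisen rearrangement into the only free ortho position through a chair transition state with the carbinol methyl equatorial, so that the (S)-C–O stereocenter is transferred suprafacially into the (R)-C–C stereocenter C4 carrying an (E)-propenyl group, followed by enolisation of the dienone.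

Step 5
Reactants: 7 3-hydroxy-4-(methoxymethoxy)-2-[(2R,3E)-pent-3-en-2-yl]benzaldehyde
Product: 8 3,4-bis(methoxymethoxy)-2-[(2R,3E)-pent-3-en-2-yl]benzaldehyde
Conditions: NaH, DMF, 0 °C; MOMCl
Reagents that add atoms: chloromethyl methyl ether, COCCl
Why: O-alkylation of the hindered phenoxide completes the bis-MOM catechol, whose C6 acetal later directs lithiation to C7.

Step 6
Reactants: 8 3,4-bis(methoxymethoxy)-2-[(2R,3E)-pent-3-en-2-yl]benzaldehyde
Product: 9 (1RS)-1-{3,4-bis(methoxymethoxy)-2-[(2R,3E)-pent-3-en-2-yl]phenyl}prop-2-en-1-ol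
Conditions: CH2=CHMgBr, THF, −78 to 0 °C; aq. NH4Cl
Reagents that add atoms: vinylmagnesium bromide, C=C[Mg]Br
Why: Grignard 1,2-addition gives the aryl vinyl carbinol, whose new carbinol centre need not be controlled because it is ionised in the next step.

Step 7
Reactants: 9 (1RS)-1-{3,4-bis(methoxymethoxy)-2-[(2R,3E)-pent-3-en-2-yl]phenyl}prop-2-en-1-ol; 10 pent-4-enal
Product: 12 (2S,3S)-3-{3,4-bis(methoxymethoxy)-2-[(2R,3E)-pent-3-en-2-yl]phenyl}-2-(prop-2-en-1-yl)pent-4-en-1-ol, via aldehyde 11 (not isolated)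
Conditions: [Ir(cod)Cl]2 (3 mol %), (R)-phosphoramidite–olefin ligand (12 mol %), (R)-diarylprolinol silyl ether (15 mol %), (MeO)2P(O)OH (5 mol %), ClCH2CH2Cl, 25 °C; then NaBH4, MeOH, 0 °C
Reagents that add atoms: none
Why: Stereodivergent iridium/enamine dual-catalytic α-allylation of a linear aldehyde with a racemic aryl vinyl carbinol, in which the chiral allyl–iridium complex fixes C1 and the chiral enamine of 10 fixes C11 independently in one branched-selective C–C bond formation (a close precedent uses a di-ortho-substituted aryl vinyl carbinol), and the epimerisable aldehyde is reduced in the same flask.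

Step 8
Reactants: 12 (2S,3S)-3-{3,4-bis(methoxymethoxy)-2-[(2R,3E)-pent-3-en-2-yl]phenyl}-2-(prop-2-en-1-yl)pent-4-en-1-ol
Product: 13 tert-butyl{[(2S,3S)-3-{3,4-bis(methoxymethoxy)-2-[(2R,3E)-pent-3-en-2-yl]phenyl}-2-(prop-2-en-1-yl)pent-4-en-1-yl]oxy}dimethylsilane
Conditions: TBSCl, imidazole, DMF, rt
Reagents that add atoms: tert-butyldimethylsilyl chloride, CC(C)(C)[Si](C)(C)Cl
Why: Routine silylation masks the C20 hydroxyl so that no alkoxide competes with the MOM group as a directing group in the later lithiation.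

Step 9
Reactants: 14 methyl (2R)-3-hydroxy-2-methylpropanoate
Product: 15 methyl (2R)-3-{[tert-butyl(dimethyl)silyl]oxy}-2-methylpropanoate
Conditions: TBSCl, imidazole, CH2Cl2, rt
Reagents that add atoms: tert-butyldimethylsilyl chloride, CC(C)(C)[Si](C)(C)Cl
Why: Routine silylation of the bought Roche ester, which supplies C15 with its methyl group and C16.

Step 10
Reactants: 15 methyl (2R)-3-{[tert-butyl(dimethyl)silyl]oxy}-2-methylpropanoate
Product: 16 (2R)-3-{[tert-butyl(dimethyl)silyl]oxy}-2-methylpropanal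
Conditions: i-Bu2AlH (1.05 equiv), CH2Cl2, −78 °C; aq. potassium sodium tartrate
Reagents that add atoms: none
Why: Partial reduction of the ester stops at the aldehyde because the tetrahedral aluminium hemiacetal is stable at −78 °C, and the α-stereocenter is untouched at this temperature.

Step 11
Reactants: 16 (2R)-3-{[tert-butyl(dimethyl)silyl]oxy}-2-methylpropanal
Product: 17 tert-butyl(dimethyl){[(2S)-2-methylbut-3-en-1-yl]oxy}silane
Conditions: Ph3PCH3Br, KN(SiMe3)2, THF, 0 °C
Reagents that add atoms: methyltriphenylphosphonium bromide, C[P+](c1ccccc1)(c1ccccc1)c1ccccc1.[Br-]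
Why: Wittig methylenation with a non-stabilised ylide at low temperature keeps the α-stereocenter, whose descriptor changes from R to S only through the CIP ranking.

Step 12
Reactants: 13 tert-butyl{[(2S,3S)-3-{3,4-bis(methoxymethoxy)-2-[(2R,3E)-pent-3-en-2-yl]phenyl}-2-(prop-2-en-1-yl)pent-4-en-1-yl]oxy}dimethylsilane; 17 tert-butyl(dimethyl){[(2S)-2-methylbut-3-en-1-yl]oxy}silane
Product: 19 (1S,4R)-1-[(2S,4E,6S)-1,7-bis{[tert-butyl(dimethyl)silyl]oxy}-6-methylhept-4-en-2-yl]-5,6-bis(methoxymethoxy)-4-methyl-1,4-dihydronaphthalene, via cyclopentene 18 (not isolated)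
Conditions: 17 (4 equiv), RuCl2(H2IMes)(=CH-C6H4-2-OiPr) (second-generation Hoveyda–Grubbs catalyst, 2 × 5 mol %), 1,4-benzoquinone (10 mol %), toluene (0.01 M), 40 °C then 70 °C, Ar sparge
Reagents that add atoms: none
Why: Olefin metathesis cascade in which the ruthenium alkylidene first closes the kinetically favoured cyclopentene 18 between the C2 vinyl and the C11 allyl group (ethene lost), the alkylidene formed from 17 then reopens this strained cis-olefin by ring-opening cross-metathesis (new C13=C14 bond), and the ruthenium left on C2 closes ring B onto the (E)-propenyl arm, forming C2=C3 and expelling the ethylidene unit as propene. The closest known reaction types are ring-rearrangement metathesis of cyclopentenes that carry a tethered olefin, ring-closing metathesis of arenes with two ortho allylic arms to 1,4-dihydronaphthalenes, and cross-metathesis of an allyl terminus with an allylically branched 1-alkene. Ring B is closed as a six-membered ring by ring-closing metathesis with both olefin carbons (C2, C3) inside the ring and the other four members (C1, C8a, C4a, C4) fixed in advance, while the five-membered ring is only a transient relay that is cleaved in the same flask. No stereocenter is created, since C1, C4, C11 and C15 are sp3 centres that metathesis does not touch, and the E/Z ratio at C13=C14 is irrelevant because both olefins are hydrogenated next. The step needs the six-ring cross-coupled product to win over the cyclopentene, oligomers and the homodimer of 17, which should be secured by release of the cyclopentene strain into a nearly strain-free benzo-fused ring, by irreversible loss of ethene and propene, by the excess of the slowly dimerising 17, and by the hindered C2=C3 olefin being inert to re-opening. 1,4-Benzoquinone is added to suppress ruthenium hydride isomerisation of the skipped diene into conjugation, which would erase C1 and C4.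

Step 13
Reactants: 19 (1S,4R)-1-[(2S,4E,6S)-1,7-bis{[tert-butyl(dimethyl)silyl]oxy}-6-methylhept-4-en-2-yl]-5,6-bis(methoxymethoxy)-4-methyl-1,4-dihydronaphthalene
Product: 20 (1S,4R)-1-[(2S,6S)-1,7-bis{[tert-butyl(dimethyl)silyl]oxy}-6-methylheptan-2-yl]-5,6-bis(methoxymethoxy)-4-methyl-1,2,3,4-tetrahydronaphthalene
Conditions: H2 (1 atm), PtO2 (5 mol %), EtOAc, rt
Reagents that add atoms: none
Why: Heterogeneous hydrogenation saturates the C2=C3 and C13=C14 olefins without creating a stereocenter, and platinum is chosen over palladium to limit double-bond migration toward C1, C4 or C15.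

Step 14
Reactants: 20 (1S,4R)-1-[(2S,6S)-1,7-bis{[tert-butyl(dimethyl)silyl]oxy}-6-methylheptan-2-yl]-5,6-bis(methoxymethoxy)-4-methyl-1,2,3,4-tetrahydronaphthalene
Product: 22 (5R,8S)-8-[(2S,6S)-1,7-bis{[tert-butyl(dimethyl)silyl]oxy}-6-methylheptan-2-yl]-3,4-bis(methoxymethoxy)-5-methyl-5,6,7,8-tetrahydronaphthalene-2-carboxylic acid, via aryllithium 21 (not isolated)
Conditions: s-BuLi (1.3 equiv), TMEDA, THF, −78 °C; CO2; 1 M HCl to pH 3, 0 °C
Reagents that add atoms: carbon dioxide, O=C=O
Why: Directed ortho-metalation, in which the C6 MOM ether directs lithiation to C7, the only ring C–H ortho to an oxygen director (C8–H is flanked by C8a), and the aryllithium is carboxylated.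

Step 15
Reactants: 22 (5R,8S)-8-[(2S,6S)-1,7-bis{[tert-butyl(dimethyl)silyl]oxy}-6-methylheptan-2-yl]-3,4-bis(methoxymethoxy)-5-methyl-5,6,7,8-tetrahydronaphthalene-2-carboxylic acid
Product: 23 (5R,8S)-3,4-dihydroxy-8-[(2S,6S)-1,7-dihydroxy-6-methylheptan-2-yl]-5-methyl-5,6,7,8-tetrahydronaphthalene-2-carboxylic acid
Conditions: 3 M HCl, THF/H2O, 45 °C
Reagents that add atoms: none
Why: Acid-catalysed hydrolysis cleaves both aryl MOM acetals and both primary silyl ethers in one operation without touching any stereocenter.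

## Compound list

1 | 3,4-dihydroxybenzaldehyde | O=Cc1ccc(O)c(O)c1 | starting material
2 | 3-hydroxy-4-(methoxymethoxy)benzaldehyde | COCOc1ccc(C=O)cc1O | intermediate
3 | rac-(3E)-pent-3-en-2-ol | C/C=C/C(C)O | starting material
4 | rac-methyl (3E)-pent-3-en-2-yl carbonate | C/C=C/C(C)OC(=O)OC | intermediate
5 | 4-(methoxymethoxy)-3-{[(2S,3E)-pent-3-en-2-yl]oxy}benzaldehyde | C/C=C/[C@H](C)Oc1cc(C=O)ccc1OCOC | intermediate
6 | (6R)-4-(methoxymethoxy)-5-oxo-6-[(2R,3E)-pent-3-en-2-yl]cyclohexa-1,3-diene-1-carbaldehyde (ortho-dienone, formed in the flask, not isolated) | O=C1C(OCOC)=CC=C(C=O)[C@H]1[C@H](C)/C=C/C | intermediate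
7 | 3-hydroxy-4-(methoxymethoxy)-2-[(2R,3E)-pent-3-en-2-yl]benzaldehyde | C/C=C/[C@@H](C)c1c(O)c(OCOC)ccc1C=O | intermediate
8 | 3,4-bis(methoxymethoxy)-2-[(2R,3E)-pent-3-en-2-yl]benzaldehyde | C/C=C/[C@@H](C)c1c(OCOC)c(OCOC)ccc1C=O | intermediate
9 | (1RS)-1-{3,4-bis(methoxymethoxy)-2-[(2R,3E)-pent-3-en-2-yl]phenyl}prop-2-en-1-ol (both carbinol epimers) | C=CC(O)c1ccc(OCOC)c(OCOC)c1[C@H](C)/C=C/C | intermediate
10 | pent-4-enal | C=CCCC=O | starting material
11 | (2S,3S)-3-{3,4-bis(methoxymethoxy)-2-[(2R,3E)-pent-3-en-2-yl]phenyl}-2-(prop-2-en-1-yl)pent-4-enal (formed in the flask, not isolated) | C=CC[C@H](C=O)[C@H](C=C)c1ccc(OCOC)c(OCOC)c1[C@H](C)/C=C/C | intermediate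
12 | (2S,3S)-3-{3,4-bis(methoxymethoxy)-2-[(2R,3E)-pent-3-en-2-yl]phenyl}-2-(prop-2-en-1-yl)pent-4-en-1-ol | C=CC[C@H](CO)[C@H](C=C)c1ccc(OCOC)c(OCOC)c1[C@H](C)/C=C/C | intermediate
13 | tert-butyl{[(2S,3S)-3-{3,4-bis(methoxymethoxy)-2-[(2R,3E)-pent-3-en-2-yl]phenyl}-2-(prop-2-en-1-yl)pent-4-en-1-yl]oxy}dimethylsilane | C=CC[C@H](CO[Si](C)(C)C(C)(C)C)[C@H](C=C)c1ccc(OCOC)c(OCOC)c1[C@H](C)/C=C/C | intermediate
14 | methyl (2R)-3-hydroxy-2-methylpropanoate | COC(=O)[C@H](C)CO | starting material
15 | methyl (2R)-3-{[tert-butyl(dimethyl)silyl]oxy}-2-methylpropanoate | COC(=O)[C@H](C)CO[Si](C)(C)C(C)(C)C | intermediate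
16 | (2R)-3-{[tert-butyl(dimethyl)silyl]oxy}-2-methylpropanal | O=C[C@H](C)CO[Si](C)(C)C(C)(C)C | intermediate
17 | tert-butyl(dimethyl){[(2S)-2-methylbut-3-en-1-yl]oxy}silane | C=C[C@H](C)CO[Si](C)(C)C(C)(C)C | intermediate
18 | tert-butyl{[(1S,2S)-2-{3,4-bis(methoxymethoxy)-2-[(2R,3E)-pent-3-en-2-yl]phenyl}cyclopent-3-en-1-yl]methoxy}dimethylsilane (formed in the flask, not isolated) | C1=C[C@H](c2ccc(OCOC)c(OCOC)c2[C@H](C)/C=C/C)[C@@H](CO[Si](C)(C)C(C)(C)C)C1 | intermediate
19 | (1S,4R)-1-[(2S,4E,6S)-1,7-bis{[tert-butyl(dimethyl)silyl]oxy}-6-methylhept-4-en-2-yl]-5,6-bis(methoxymethoxy)-4-methyl-1,4-dihydronaphthalene | C[C@H](CO[Si](C)(C)C(C)(C)C)/C=C/C[C@H](CO[Si](C)(C)C(C)(C)C)[C@@H]1C=C[C@@H](C)c2c1ccc(OCOC)c2OCOC | intermediate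
20 | (1S,4R)-1-[(2S,6S)-1,7-bis{[tert-butyl(dimethyl)silyl]oxy}-6-methylheptan-2-yl]-5,6-bis(methoxymethoxy)-4-methyl-1,2,3,4-tetrahydronaphthalene | C[C@H](CO[Si](C)(C)C(C)(C)C)CCC[C@H](CO[Si](C)(C)C(C)(C)C)[C@@H]1CC[C@@H](C)c2c1ccc(OCOC)c2OCOC | intermediate
21 | {(5R,8S)-8-[(2S,6S)-1,7-bis{[tert-butyl(dimethyl)silyl]oxy}-6-methylheptan-2-yl]-3,4-bis(methoxymethoxy)-5-methyl-5,6,7,8-tetrahydronaphthalen-2-yl}lithium (formed in the flask, not isolated) | C[C@H](CO[Si](C)(C)C(C)(C)C)CCC[C@H](CO[Si](C)(C)C(C)(C)C)[C@@H]1CC[C@@H](C)c2c1cc([Li])c(OCOC)c2OCOC | intermediate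
22 | (5R,8S)-8-[(2S,6S)-1,7-bis{[tert-butyl(dimethyl)silyl]oxy}-6-methylheptan-2-yl]-3,4-bis(methoxymethoxy)-5-methyl-5,6,7,8-tetrahydronaphthalene-2-carboxylic acid | C[C@H](CO[Si](C)(C)C(C)(C)C)CCC[C@H](CO[Si](C)(C)C(C)(C)C)[C@@H]1CC[C@@H](C)c2c1cc(C(=O)O)c(OCOC)c2OCOC | intermediate
23 | (5R,8S)-3,4-dihydroxy-8-[(2S,6S)-1,7-dihydroxy-6-methylheptan-2-yl]-5-methyl-5,6,7,8-tetrahydronaphthalene-2-carboxylic acid | C[C@H](CO)CCC[C@H](CO)[C@@H]1CC[C@@H](C)c2c1cc(C(=O)O)c(O)c2O | target

## Step count and risks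

Total step count: 15.
Longest linear sequence: 11 steps (1 → 2 → 5 → 7 → 8 → 9 → 12 → 13 → 19 → 20 → 22 → 23; steps 1, 3–8, 12–15).

Steps most likely to fail:

1. Step 12. The cascade may stall at the five-ring stage, or lose material to oligomerisation and non-productive cross-metathesis, because three olefins of the substrate and the partner compete for the catalyst. Fallback: the side chain would be completed and saturated before ring closure, so that only the two benzylic olefins remain and a single ring-closing metathesis is possible. It sets out from 9, 10 and 17 and comes back to the route at 20. Cross-metathesis of 10 with 17 (second-generation Grubbs catalyst RuCl2(H2IMes)(PCy3)(=CHPh), CH2Cl2, 40 °C) would give the unsaturated chain aldehyde F1; hydrogenation (H2, PtO2, EtOAc) would give the saturated chain aldehyde F2; the iridium/enamine allylation of step 7 applied to 9 and F2 would give the α-allylated aldehyde F3; NaBH4 would give the primary alcohol F4; TBSCl/imidazole would give the bis-silyl ether F5; ring-closing metathesis of its only two olefins (second-generation Grubbs catalyst, CH2Cl2, 40 °C) would give the 1,4-dihydronaphthalene F6; and H2/PtO2 would give 20.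

2. Step 7. Ionisation of the hindered, electron-rich carbinol may be slow or unselective, and acid-promoted side reactions may erode the branched selectivity and the diastereocontrol. Fallback: auxiliary control in place of dual catalysis. It sets out from 8 and comes back at 12. A Horner–Wadsworth–Emmons reaction of 8 with diethyl {2-[(4S)-4-benzyl-2-oxo-1,3-oxazolidin-3-yl]-2-oxoethyl}phosphonate (LiCl, i-Pr2NEt, MeCN) would give the (E)-enoyl imide F7. CuBr·SMe2-mediated 1,4-addition of vinylmagnesium bromide to the chelated s-cis imide, anti to the benzyl group, would give the β-vinyl imide F8 (C1 set). Alkylation of its (Z)-enolate (NaN(SiMe3)2, allyl iodide, THF, −78 °C), again anti to the benzyl group, would give the α-allyl imide F9 (C11 set). LiBH4 would release the auxiliary and give 12.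

3. Step 3. The catalyst may discriminate poorly between the two termini of the small 1,3-dimethylallyl unit, so that the ether, and with it C4, is formed with insufficient enantiomeric purity. Fallback: a resolved alcohol and an SN2 etherification in place of π-allyl catalysis. It sets out from 3 and 2 and comes back at 5. Lipase-catalysed kinetic resolution of 3 (Candida antarctica lipase B, vinyl acetate) would give the (R)-acetate F10; methanolysis (K2CO3, MeOH) would give the (R)-alcohol F11; and a Mitsunobu reaction of F11 with phenol 2 (PPh3, DIAD, THF, 0 °C) would give 5 with inversion.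

## Further compounds

F1 | step 12 | (4E,6S)-7-{[tert-butyl(dimethyl)silyl]oxy}-6-methylhept-4-enal | O=CCC/C=C/[C@H](C)CO[Si](C)(C)C(C)(C)C
F2 | step 12 | (6S)-7-{[tert-butyl(dimethyl)silyl]oxy}-6-methylheptanal | O=CCCCC[C@H](C)CO[Si](C)(C)C(C)(C)C
F3 | step 12 | (2S,6S)-2-[(1S)-1-{3,4-bis(methoxymethoxy)-2-[(2R,3E)-pent-3-en-2-yl]phenyl}prop-2-en-1-yl]-7-{[tert-butyl(dimethyl)silyl]oxy}-6-methylheptanal | C[C@H](CO[Si](C)(C)C(C)(C)C)CCC[C@H](C=O)[C@H](C=C)c1ccc(OCOC)c(OCOC)c1[C@H](C)/C=C/C
F4 | step 12 | (2S,6S)-2-[(1S)-1-{3,4-bis(methoxymethoxy)-2-[(2R,3E)-pent-3-en-2-yl]phenyl}prop-2-en-1-yl]-7-{[tert-butyl(dimethyl)silyl]oxy}-6-methylheptan-1-ol | C[C@H](CO[Si](C)(C)C(C)(C)C)CCC[C@H](CO)[C@H](C=C)c1ccc(OCOC)c(OCOC)c1[C@H](C)/C=C/C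
F5 | step 12 | tert-butyl{[(2S,6S)-2-[(1S)-1-{3,4-bis(methoxymethoxy)-2-[(2R,3E)-pent-3-en-2-yl]phenyl}prop-2-en-1-yl]-7-{[tert-butyl(dimethyl)silyl]oxy}-6-methylheptyl]oxy}dimethylsilane | C[C@H](CO[Si](C)(C)C(C)(C)C)CCC[C@H](CO[Si](C)(C)C(C)(C)C)[C@H](C=C)c1ccc(OCOC)c(OCOC)c1[C@H](C)/C=C/C
F6 | step 12 | (1S,4R)-1-[(2S,6S)-1,7-bis{[tert-butyl(dimethyl)silyl]oxy}-6-methylheptan-2-yl]-5,6-bis(methoxymethoxy)-4-methyl-1,4-dihydronaphthalene | C[C@H](CO[Si](C)(C)C(C)(C)C)CCC[C@H](CO[Si](C)(C)C(C)(C)C)[C@@H]1C=C[C@@H](C)c2c1ccc(OCOC)c2OCOC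
F7 | step 7 | (4S)-4-benzyl-3-[(2E)-3-{3,4-bis(methoxymethoxy)-2-[(2R,3E)-pent-3-en-2-yl]phenyl}prop-2-enoyl]-1,3-oxazolidin-2-one | O=C(/C=C/c1ccc(OCOC)c(OCOC)c1[C@H](C)/C=C/C)N1[C@@H](Cc2ccccc2)COC1=O
F8 | step 7 | (4S)-4-benzyl-3-[(3R)-3-{3,4-bis(methoxymethoxy)-2-[(2R,3E)-pent-3-en-2-yl]phenyl}pent-4-enoyl]-1,3-oxazolidin-2-one | O=C(C[C@H](C=C)c1ccc(OCOC)c(OCOC)c1[C@H](C)/C=C/C)N1[C@@H](Cc2ccccc2)COC1=O
F9 | step 7 | (4S)-4-benzyl-3-[(2S,3S)-3-{3,4-bis(methoxymethoxy)-2-[(2R,3E)-pent-3-en-2-yl]phenyl}-2-(prop-2-en-1-yl)pent-4-enoyl]-1,3-oxazolidin-2-one | O=C([C@@H](CC=C)[C@H](C=C)c1ccc(OCOC)c(OCOC)c1[C@H](C)/C=C/C)N1[C@@H](Cc2ccccc2)COC1=O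
F10 | step 3 | (2R,3E)-pent-3-en-2-yl acetate | C/C=C/[C@@H](C)OC(C)=O
F11 | step 3 | (2R,3E)-pent-3-en-2-ol | C/C=C/[C@@H](C)O
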